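## Retrosynthetic overview

1. Target 22 ⇒ ring-closing metathesis at C1=C10 of diene 21. C3–OH and C2–C3 come from a chiral phosphoric acid allylboration of enal 18, and C4=C5 from a Wittig reaction on aldehyde 16.
2. The C8 angelate and C9 acetate ⇒ threo diol 12 ⇒ hydroxyl-directed singlet-oxygen ene reaction of prenyl carbinol 10 (sets C9 and creates the isopropenyl group).
3. C7–C8 ⇒ chromium-mediated allylation of prenal 7 with 3-(bromomethyl)butenolide 6 (sets C7 and C8 from C6).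
4. 6 ⇒ α-methylene lactone 4 ⇒ organocatalytic enantioselective 2-(ethoxycarbonyl)allylboration–lactonisation of silyloxyacetaldehyde 1 with boronate 2 (sets C6, the first stereocentre).
5. Ring order: γ-lactone first (step 1), ten-membered carbocycle last (step 11).

Assumption: germacrane numbering (C1–C15) is used for positions in all intermediates, and the facial sense of both BINOL-derived acid catalysts is assigned by analogy with allylB(pin) additions (the antipodal catalyst would be used if the sense proved opposite).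

## Route

Step 1
Reactants: 1 2-{[tert-butyl(dimethyl)silyl]oxy}acetaldehyde; 2 ethyl 2-[(4,4,5,5-tetramethyl-1,3,2-dioxaborolan-2-yl)methyl]prop-2-enoate
Product: 4 (5S)-5-({[tert-butyl(dimethyl)silyl]oxy}methyl)-3-methylideneoxolan-2-one, via borate ester 3 (not isolated)
Conditions: (S)-TRIP N-triflylphosphoramide [(S)-3,3'-bis(2,4,6-triisopropylphenyl)-1,1'-binaphthyl-2,2'-diyl N-triflylphosphoramide] (5 mol %), 4 Å MS, toluene, −20 °C to rt, then 40 °C
Reagents that add atoms: none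
Why: Proposed new method: an enantioselective Brønsted-acid-catalysed 2-(alkoxycarbonyl)allylboration–lactonisation, in which the strongly acidic chiral N-triflylphosphoramide hydrogen-bonds to a pinacol oxygen of the electron-poor boronate 2 (raising the Lewis acidity of boron) and to the formyl C–H of 1 in a closed six-membered chair transition state, so that C6 (S) is set by the catalyst and borate 3 then lactonises under the same acid with loss of ethyl pinacol borate; the closest known reactions are the chiral phosphoric acid-catalysed allylboration of aldehydes with allylB(pin) (not shown for 2-alkoxycarbonyl reagents) and the achiral triflic acid-catalysed addition–lactonisation of 2-alkoxycarbonyl allylboronates.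

Step 2
Reactants: 4 (5S)-5-({[tert-butyl(dimethyl)silyl]oxy}methyl)-3-methylideneoxolan-2-one
Product: 6 (5S)-3-(bromomethyl)-5-({[tert-butyl(dimethyl)silyl]oxy}methyl)furan-2(5H)-one, via dibromide 5 (not isolated)
Conditions: Br2, CH2Cl2, 0 °C to rt; then Et3N, 0 °C
Reagents that add atoms: bromine (BrBr)
Why: Bromination of the exocyclic alkene followed by E2 dehydrobromination across C7–C11 gives the conjugated 3-(bromomethyl)butenolide, a known way to turn an α-methylene lactone into an allylating agent, and C6 is untouched because base contact is cold and brief.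

Step 3
Reactants: 6 (5S)-3-(bromomethyl)-5-({[tert-butyl(dimethyl)silyl]oxy}methyl)furan-2(5H)-one; 7 3-methylbut-2-enal
Product: 10 (4R,5S)-5-({[tert-butyl(dimethyl)silyl]oxy}methyl)-4-[(1S)-1-hydroxy-3-methylbut-2-en-1-yl]-3-methylideneoxolan-2-one, via allylchromium dichloride 8 (not isolated), via chromium alkoxide 9 (not isolated)
Conditions: CrCl2 (2.5 equiv), THF, 0 °C to rt; then water
Reagents that add atoms: none
Why: Nozaki–Hiyama–Kishi allylation in which the trivalent allylchromium species 8 adds 1,2 to the enal through C7 in a Zimmerman–Traxler chair, the ring-locked E geometry of the allyl unit giving the anti C7/C8 relation and approach opposite to the C6 substituent giving the trans lactone, so C7 and C8 are both relayed from C6.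

Step 4
Reactants: 10 (4R,5S)-5-({[tert-butyl(dimethyl)silyl]oxy}methyl)-4-[(1S)-1-hydroxy-3-methylbut-2-en-1-yl]-3-methylideneoxolan-2-one
Product: 12 (4R,5S)-5-({[tert-butyl(dimethyl)silyl]oxy}methyl)-4-[(1R,2R)-1,2-dihydroxy-3-methylbut-3-en-1-yl]-3-methylideneoxolan-2-one, via hydroperoxide 11 (not isolated)
Conditions: O2, visible light, tetraphenylporphyrin (cat.), CCl4, 0 °C; then PPh3, 0 °C to rt
Reagents that add atoms: dioxygen (O=O)
Why: Hydroxyl-directed Schenck ene reaction of singlet oxygen, in which 1,3-allylic strain from the cis methyl group fixes the carbinol conformation and O–H···O hydrogen bonding steers oxygen to C9 to give the threo (1R,2R) hydroperoxide with hydrogen abstraction from a methyl group (creating the isopropenyl group), the electron-poor methylidene lactone being inert and PPh3 reducing the hydroperoxide to the alcohol.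

Step 5
Reactants: 12 (4R,5S)-5-({[tert-butyl(dimethyl)silyl]oxy}methyl)-4-[(1R,2R)-1,2-dihydroxy-3-methylbut-3-en-1-yl]-3-methylideneoxolan-2-one
Product: 13 (1R,2R)-1-[(2S,3R)-2-({[tert-butyl(dimethyl)silyl]oxy}methyl)-4-methylidene-5-oxooxolan-3-yl]-1-hydroxy-3-methylbut-3-en-2-yl acetate
Conditions: AcCl (1.05 equiv), 2,4,6-collidine, CH2Cl2, −78 °C
Reagents that add atoms: acetyl chloride (CC(Cl)=O)
Why: Site-selective acylation at low temperature of the more accessible allylic C9 hydroxyl, the C8 hydroxyl being flanked by the ring carbon C7 and hydrogen-bonded to the lactone carbonyl.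

Step 6
Reactants: 13 (1R,2R)-1-[(2S,3R)-2-({[tert-butyl(dimethyl)silyl]oxy}methyl)-4-methylidene-5-oxooxolan-3-yl]-1-hydroxy-3-methylbut-3-en-2-yl acetate
Product: 14 (1R,2R)-2-acetoxy-1-[(2S,3S)-2-({[tert-butyl(dimethyl)silyl]oxy}methyl)-4-methylidene-5-oxooxolan-3-yl]-3-methylbut-3-en-1-yl (2Z)-2-methylbut-2-enoate
Conditions: angelic acid, 2,4,6-trichlorobenzoyl chloride, Et3N, toluene, rt; then 13, 60 °C
Reagents that add atoms: angelic acid, (2Z)-2-methylbut-2-enoic acid (C/C=C(/C)C(=O)O)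
Why: Yamaguchi-type mixed-anhydride esterification without a nucleophilic catalyst acylates the hindered C8 hydroxyl while keeping the Z geometry of the angelate, which nucleophilic amine catalysts tend to isomerise to the tiglate.

Step 7
Reactants: 14 (1R,2R)-2-acetoxy-1-[(2S,3S)-2-({[tert-butyl(dimethyl)silyl]oxy}methyl)-4-methylidene-5-oxooxolan-3-yl]-3-methylbut-3-en-1-yl (2Z)-2-methylbut-2-enoate
Product: 15 (1R,2R)-2-acetoxy-1-[(2S,3S)-2-(hydroxymethyl)-4-methylidene-5-oxooxolan-3-yl]-3-methylbut-3-en-1-yl (2Z)-2-methylbut-2-enoate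
Conditions: HF·pyridine, pyridine, THF, 0 °C to rt
Reagents that add atoms: none
Why: Fluoride-mediated desilylation of the primary silyl ether in a buffered acidic medium that leaves the esters, the allylic acetate and the methylidene lactone untouched and causes no acyl migration.

Step 8
Reactants: 15 (1R,2R)-2-acetoxy-1-[(2S,3S)-2-(hydroxymethyl)-4-methylidene-5-oxooxolan-3-yl]-3-methylbut-3-en-1-yl (2Z)-2-methylbut-2-enoate
Product: 16 (1R,2R)-2-acetoxy-1-[(2S,3R)-2-formyl-4-methylidene-5-oxooxolan-3-yl]-3-methylbut-3-en-1-yl (2Z)-2-methylbut-2-enoate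
Conditions: Dess–Martin periodinane, CH2Cl2, 0 °C to rt
Reagents that add atoms: none
Why: Dess–Martin oxidation of the primary alcohol under non-basic conditions gives the α-oxygenated aldehyde without epimerising C6 (the aldehyde is used crude).

Step 9
Reactants: 16 (1R,2R)-2-acetoxy-1-[(2S,3R)-2-formyl-4-methylidene-5-oxooxolan-3-yl]-3-methylbut-3-en-1-yl (2Z)-2-methylbut-2-enoate; 17 2-(triphenylphosphoranylidene)propanal
Product: 18 (1R,2R)-2-acetoxy-3-methyl-1-{(2R,3S)-4-methylidene-2-[(1E)-2-methyl-3-oxoprop-1-en-1-yl]-5-oxooxolan-3-yl}but-3-en-1-yl (2Z)-2-methylbut-2-enoate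
Conditions: toluene, 40 °C
Reagents that add atoms: none
Why: Wittig olefination with the formyl-stabilised ylide is aldehyde-selective and gives the (E)-trisubstituted C4=C5 enal, the neutral conditions sparing C6 and the methylidene lactone.

Step 10
Reactants: 18 (1R,2R)-2-acetoxy-3-methyl-1-{(2R,3S)-4-methylidene-2-[(1E)-2-methyl-3-oxoprop-1-en-1-yl]-5-oxooxolan-3-yl}but-3-en-1-yl (2Z)-2-methylbut-2-enoate; 19 4,4,5,5-tetramethyl-2-(prop-2-en-1-yl)-1,3,2-dioxaborolane
Product: 21 (1R,2R)-2-acetoxy-1-{(2R,3S)-2-[(1E,3S)-3-hydroxy-2-methylhexa-1,5-dien-1-yl]-4-methylidene-5-oxooxolan-3-yl}-3-methylbut-3-en-1-yl (2Z)-2-methylbut-2-enoate, via borate ester 20 (not isolated)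
Conditions: (S)-TRIP [(S)-3,3'-bis(2,4,6-triisopropylphenyl)-1,1'-binaphthyl-2,2'-diyl hydrogen phosphate] (5 mol %), toluene, −30 °C; aqueous work-up
Reagents that add atoms: none
Why: Chiral phosphoric acid-catalysed allylboration of the enal through a closed chair transition state in which the catalyst binds a boronate oxygen and the formyl hydrogen, so that C3 (S) is set by the catalyst while the esters and the methylidene lactone do not react and the C3 hydroxyl needs no protecting group.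

Step 11
Reactants: 21 (1R,2R)-2-acetoxy-1-{(2R,3S)-2-[(1E,3S)-3-hydroxy-2-methylhexa-1,5-dien-1-yl]-4-methylidene-5-oxooxolan-3-yl}-3-methylbut-3-en-1-yl (2Z)-2-methylbut-2-enoate
Product: 22 (3S,6R,7S,8R,9R)-9-acetoxy-3-hydroxy-8-{[(2Z)-2-methylbut-2-enoyl]oxy}germacra-1(10)Z,4E,11(13)-trien-12,6-olide (CNP0265116.2)
Conditions: second-generation Grubbs catalyst [RuCl2(=CHPh)(H2IMes)(PCy3)] (10 mol %), toluene (1 mM), 80 °C
Reagents that add atoms: none
Why: Ring-closing olefin metathesis between the C1 vinyl group and the C10 isopropenyl group releases ethene and forms the trisubstituted C1=C10 bond with ring-cis (Z) geometry, the low-strain option in a ten-membered ring that already holds the E C4=C5 bond, while closure onto the exocyclic methylidene would need an eight-membered ring containing an E double bond.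

## Compound list

1 | 2-{[tert-butyl(dimethyl)silyl]oxy}acetaldehyde | O=CCO[Si](C)(C)C(C)(C)C | starting material
2 | ethyl 2-[(4,4,5,5-tetramethyl-1,3,2-dioxaborolan-2-yl)methyl]prop-2-enoate | C=C(CB1OC(C)(C)C(C)(C)O1)C(=O)OCC | starting material
3 | ethyl (4S)-5-{[tert-butyl(dimethyl)silyl]oxy}-2-methylidene-4-[(4,4,5,5-tetramethyl-1,3,2-dioxaborolan-2-yl)oxy]pentanoate | C=C(C[C@H](OB1OC(C)(C)C(C)(C)O1)CO[Si](C)(C)C(C)(C)C)C(=O)OCC | intermediate (not isolated)
4 | (5S)-5-({[tert-butyl(dimethyl)silyl]oxy}methyl)-3-methylideneoxolan-2-one | C=C1C(=O)O[C@H](CO[Si](C)(C)C(C)(C)C)C1 | intermediate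
5 | (5S)-3-bromo-3-(bromomethyl)-5-({[tert-butyl(dimethyl)silyl]oxy}methyl)oxolan-2-one (both C3 epimers) | BrCC1(Br)C[C@@H](CO[Si](C)(C)C(C)(C)C)OC1=O | intermediate (not isolated)
6 | (5S)-3-(bromomethyl)-5-({[tert-butyl(dimethyl)silyl]oxy}methyl)furan-2(5H)-one | BrCC1=C[C@@H](CO[Si](C)(C)C(C)(C)C)OC1=O | intermediate
7 | 3-methylbut-2-enal | CC(C)=CC=O | starting material
8 | {[(5S)-5-({[tert-butyl(dimethyl)silyl]oxy}methyl)-2-oxo-2,5-dihydrofuran-3-yl]methyl}chromium dichloride | Cl[Cr](Cl)CC1=C[C@@H](CO[Si](C)(C)C(C)(C)C)OC1=O | intermediate (not isolated)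
9 | dichlorochromium alkoxide of 10 (O–CrCl2 at C8) | C=C1C(=O)O[C@H](CO[Si](C)(C)C(C)(C)C)[C@H]1[C@@H](O[Cr](Cl)Cl)C=C(C)C | intermediate (not isolated)
10 | (4R,5S)-5-({[tert-butyl(dimethyl)silyl]oxy}methyl)-4-[(1S)-1-hydroxy-3-methylbut-2-en-1-yl]-3-methylideneoxolan-2-one | C=C1C(=O)O[C@H](CO[Si](C)(C)C(C)(C)C)[C@H]1[C@@H](O)C=C(C)C | intermediate
11 | (4R,5S)-5-({[tert-butyl(dimethyl)silyl]oxy}methyl)-4-[(1R,2R)-2-hydroperoxy-1-hydroxy-3-methylbut-3-en-1-yl]-3-methylideneoxolan-2-one | C=C1C(=O)O[C@H](CO[Si](C)(C)C(C)(C)C)[C@H]1[C@@H](O)[C@H](OO)C(C)=C | intermediate (not isolated)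
12 | (4R,5S)-5-({[tert-butyl(dimethyl)silyl]oxy}methyl)-4-[(1R,2R)-1,2-dihydroxy-3-methylbut-3-en-1-yl]-3-methylideneoxolan-2-one | C=C1C(=O)O[C@H](CO[Si](C)(C)C(C)(C)C)[C@H]1[C@@H](O)[C@H](O)C(C)=C | intermediate
13 | (1R,2R)-1-[(2S,3R)-2-({[tert-butyl(dimethyl)silyl]oxy}methyl)-4-methylidene-5-oxooxolan-3-yl]-1-hydroxy-3-methylbut-3-en-2-yl acetate | C=C1C(=O)O[C@H](CO[Si](C)(C)C(C)(C)C)[C@H]1[C@@H](O)[C@H](OC(C)=O)C(C)=C | intermediate
14 | (1R,2R)-2-acetoxy-1-[(2S,3S)-2-({[tert-butyl(dimethyl)silyl]oxy}methyl)-4-methylidene-5-oxooxolan-3-yl]-3-methylbut-3-en-1-yl (2Z)-2-methylbut-2-enoate | C=C1C(=O)O[C@H](CO[Si](C)(C)C(C)(C)C)[C@H]1[C@@H](OC(=O)/C(C)=C\C)[C@H](OC(C)=O)C(C)=C | intermediate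
15 | (1R,2R)-2-acetoxy-1-[(2S,3S)-2-(hydroxymethyl)-4-methylidene-5-oxooxolan-3-yl]-3-methylbut-3-en-1-yl (2Z)-2-methylbut-2-enoate | C=C1C(=O)O[C@H](CO)[C@H]1[C@@H](OC(=O)/C(C)=C\C)[C@H](OC(C)=O)C(C)=C | intermediate
16 | (1R,2R)-2-acetoxy-1-[(2S,3R)-2-formyl-4-methylidene-5-oxooxolan-3-yl]-3-methylbut-3-en-1-yl (2Z)-2-methylbut-2-enoate | C=C1C(=O)O[C@H](C=O)[C@H]1[C@@H](OC(=O)/C(C)=C\C)[C@H](OC(C)=O)C(C)=C | intermediate
17 | 2-(triphenylphosphoranylidene)propanal | CC(C=O)=P(c1ccccc1)(c1ccccc1)c1ccccc1 | starting material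
18 | (1R,2R)-2-acetoxy-3-methyl-1-{(2R,3S)-4-methylidene-2-[(1E)-2-methyl-3-oxoprop-1-en-1-yl]-5-oxooxolan-3-yl}but-3-en-1-yl (2Z)-2-methylbut-2-enoate | C=C1C(=O)O[C@H](/C=C(\C)C=O)[C@H]1[C@@H](OC(=O)/C(C)=C\C)[C@H](OC(C)=O)C(C)=C | intermediate
19 | 4,4,5,5-tetramethyl-2-(prop-2-en-1-yl)-1,3,2-dioxaborolane | C=CCB1OC(C)(C)C(C)(C)O1 | starting material
20 | O-pinacolboryl ether of 21 (boron on the C3 oxygen) | C=C1C(=O)O[C@H](/C=C(\C)[C@@H](OB2OC(C)(C)C(C)(C)O2)CC=C)[C@H]1[C@@H](OC(=O)/C(C)=C\C)[C@H](OC(C)=O)C(C)=C | intermediate (not isolated)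
21 | (1R,2R)-2-acetoxy-1-{(2R,3S)-2-[(1E,3S)-3-hydroxy-2-methylhexa-1,5-dien-1-yl]-4-methylidene-5-oxooxolan-3-yl}-3-methylbut-3-en-1-yl (2Z)-2-methylbut-2-enoate | C=C1C(=O)O[C@H](/C=C(\C)[C@@H](O)CC=C)[C@H]1[C@@H](OC(=O)/C(C)=C\C)[C@H](OC(C)=O)C(C)=C | intermediate
22 | (3S,6R,7S,8R,9R)-9-acetoxy-3-hydroxy-8-{[(2Z)-2-methylbut-2-enoyl]oxy}germacra-1(10)Z,4E,11(13)-trien-12,6-olide | C=C1C(=O)O[C@@H]2/C=C(\C)[C@@H](O)C/C=C(/C)[C@@H](OC(C)=O)[C@H](OC(=O)/C(C)=C\C)[C@@H]12 | target

## Step count and risks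

Total steps: 11. Longest linear sequence: 11 (1 → 22; compounds 2, 7, 17, 19 and the reagents are purchased).

Three steps most likely to fail:

Step 1 (the proposed new method). The electron-poor boronate 2 may react too slowly with a chiral acid, or the enantioselectivity may be low. The fallback uses known chemistry, sets out from 1 and comes back at 4. Aldehyde 1 is allylated with ethyl 2-(bromomethyl)acrylate under catalytic asymmetric Nozaki–Hiyama–Kishi conditions (CrCl2 10 mol %, a chiral carbazole bis(oxazoline) ligand, Mn powder, Me3SiCl, THF), a known enantioselective 2-(alkoxycarbonyl)allylation. This gives the silyl ether ethyl (4S)-5-{[tert-butyl(dimethyl)silyl]oxy}-2-methylidene-4-[(trimethylsilyl)oxy]pentanoate F1, which is not isolated. Dilute aqueous HCl in the work-up frees ethyl (4S)-5-{[tert-butyl(dimethyl)silyl]oxy}-4-hydroxy-2-methylidenepentanoate F2, and catalytic TsOH in toluene lactonises it to 4.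

Step 5 (site-selective acetylation of diol 12). If the C8 hydroxyl competes or the acetyl group migrates, the two oxygens are introduced one after the other instead; this fallback sets out from 10 and comes back at 14.
- Allylic alcohol 10 is epoxidised with mCPBA (hydroxyl-directed and threo-selective for an allylic alcohol with a cis alkene substituent) to (4R,5S)-5-({[tert-butyl(dimethyl)silyl]oxy}methyl)-4-{(R)-[(2S)-3,3-dimethyloxiran-2-yl](hydroxy)methyl}-3-methylideneoxolan-2-one F3.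
- Its only free hydroxyl (C8) is esterified with angelic acid under the mixed-anhydride conditions of step 6 to (R)-[(2S,3S)-2-({[tert-butyl(dimethyl)silyl]oxy}methyl)-4-methylidene-5-oxooxolan-3-yl][(2S)-3,3-dimethyloxiran-2-yl]methyl (2Z)-2-methylbut-2-enoate F4.
- Me3SiOTf and 2,6-lutidine (toluene, −78 °C) open the epoxide at its tertiary carbon with loss of a methyl proton to give (1R,2R)-1-[(2S,3S)-2-({[tert-butyl(dimethyl)silyl]oxy}methyl)-4-methylidene-5-oxooxolan-3-yl]-3-methyl-2-[(trimethylsilyl)oxy]but-3-en-1-yl (2Z)-2-methylbut-2-enoate F5, which is not isolated.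
- Dilute acid in the work-up gives (1R,2R)-1-[(2S,3S)-2-({[tert-butyl(dimethyl)silyl]oxy}methyl)-4-methylidene-5-oxooxolan-3-yl]-2-hydroxy-3-methylbut-3-en-1-yl (2Z)-2-methylbut-2-enoate F6, whose single free hydroxyl (C9) is acetylated (AcCl, pyridine) to give 14.

Step 11 (ring-closing metathesis to a strained ten-membered ring with a trisubstituted alkene). The free C3 carbinol may favour oligomerisation or ruthenium hydride side reactions. The fallback closes the ring at the ketone oxidation level and sets C3 last; it sets out from 21 and comes back at 22, and it does not help if the hindered isopropenyl group itself is the obstacle. Dess–Martin oxidation of 21 gives (1R,2R)-2-acetoxy-3-methyl-1-{(2R,3S)-4-methylidene-2-[(1E)-2-methyl-3-oxohexa-1,5-dien-1-yl]-5-oxooxolan-3-yl}but-3-en-1-yl (2Z)-2-methylbut-2-enoate F7. Ring-closing metathesis of this hydroxyl-free dienone (second-generation Hoveyda–Grubbs catalyst [RuCl2(=CH-C6H4-2-OiPr)(H2IMes)], toluene, 80 °C) gives (6R,7S,8R,9R)-9-acetoxy-8-{[(2Z)-2-methylbut-2-enoyl]oxy}-3-oxogermacra-1(10)Z,4E,11(13)-trien-12,6-olide F8. Corey–Bakshi–Shibata reduction of the enone ((R)-2-methyl-CBS-oxazaborolidine, catecholborane, toluene, −78 °C) then sets C3 (S) under reagent control and gives 22.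

## Further compounds

F1 | step 1 | ethyl (4S)-5-{[tert-butyl(dimethyl)silyl]oxy}-2-methylidene-4-[(trimethylsilyl)oxy]pentanoate | C=C(C[C@H](O[Si](C)(C)C)CO[Si](C)(C)C(C)(C)C)C(=O)OCC
F2 | step 1 | ethyl (4S)-5-{[tert-butyl(dimethyl)silyl]oxy}-4-hydroxy-2-methylidenepentanoate | C=C(C[C@H](O)CO[Si](C)(C)C(C)(C)C)C(=O)OCC
F3 | step 5 | (4R,5S)-5-({[tert-butyl(dimethyl)silyl]oxy}methyl)-4-{(R)-[(2S)-3,3-dimethyloxiran-2-yl](hydroxy)methyl}-3-methylideneoxolan-2-one | C=C1C(=O)O[C@H](CO[Si](C)(C)C(C)(C)C)[C@H]1[C@@H](O)[C@@H]2OC2(C)C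
F4 | step 5 | (R)-[(2S,3S)-2-({[tert-butyl(dimethyl)silyl]oxy}methyl)-4-methylidene-5-oxooxolan-3-yl][(2S)-3,3-dimethyloxiran-2-yl]methyl (2Z)-2-methylbut-2-enoate | C=C1C(=O)O[C@H](CO[Si](C)(C)C(C)(C)C)[C@H]1[C@@H](OC(=O)/C(C)=C\C)[C@@H]2OC2(C)C
F5 | step 5 | (1R,2R)-1-[(2S,3S)-2-({[tert-butyl(dimethyl)silyl]oxy}methyl)-4-methylidene-5-oxooxolan-3-yl]-3-methyl-2-[(trimethylsilyl)oxy]but-3-en-1-yl (2Z)-2-methylbut-2-enoate | C=C1C(=O)O[C@H](CO[Si](C)(C)C(C)(C)C)[C@H]1[C@@H](OC(=O)/C(C)=C\C)[C@H](O[Si](C)(C)C)C(C)=C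
F6 | step 5 | (1R,2R)-1-[(2S,3S)-2-({[tert-butyl(dimethyl)silyl]oxy}methyl)-4-methylidene-5-oxooxolan-3-yl]-2-hydroxy-3-methylbut-3-en-1-yl (2Z)-2-methylbut-2-enoate | C=C1C(=O)O[C@H](CO[Si](C)(C)C(C)(C)C)[C@H]1[C@@H](OC(=O)/C(C)=C\C)[C@H](O)C(C)=C
F7 | step 11 | (1R,2R)-2-acetoxy-3-methyl-1-{(2R,3S)-4-methylidene-2-[(1E)-2-methyl-3-oxohexa-1,5-dien-1-yl]-5-oxooxolan-3-yl}but-3-en-1-yl (2Z)-2-methylbut-2-enoate | C=C1C(=O)O[C@H](/C=C(\C)C(=O)CC=C)[C@H]1[C@@H](OC(=O)/C(C)=C\C)[C@H](OC(C)=O)C(C)=C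
F8 | step 11 | (6R,7S,8R,9R)-9-acetoxy-8-{[(2Z)-2-methylbut-2-enoyl]oxy}-3-oxogermacra-1(10)Z,4E,11(13)-trien-12,6-olide | C=C1C(=O)O[C@@H]2/C=C(\C)C(=O)C/C=C(/C)[C@@H](OC(C)=O)[C@H](OC(=O)/C(C)=C\C)[C@@H]12
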